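**Plan**
1. Cuts: first the S–O bond of a tosyl group on the 3'-OH. Then, in one stroke, the pyran O4–CMe2 bond, the C5–CH= bond and the C3–CH2 (prenyl) bond, which leads back to a bis-ether with 1,1-dimethylallyl on O-2 and 1,1-dimethylpropargyl on O-4. Then those two O–C bonds, and last the C1–C(=O) bond.
2. Enabling feature: on the fully substituted phloroglucinol ring (C1 aroyl, C2 OH, C3 prenyl, C4 pyran O, C5 pyran CH=, C6 OH) each isoprenoid C–C bond is ortho to a ring oxygen (C3 beside O-2, C5 beside O-4), so each is an aryl ether Claisen retron. C1, the other neighbour of O-2, is occupied by the aroyl group, and C3 and C5 are the only ring CH sites of the precursor.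
3. Forward order: both benzene rings are bought and joined by Friedel–Crafts acylation. O-4 (Cu) and then O-2 (Pd) are etherified. The 2H-pyran is the only ring made and closes last, inside the thermal cascade; hydroxide then frees the 3'-OH.
4. Stereochemistry: none has to be created. There is no stereocentre, the chromene alkene is ring-locked cis, and the prenyl alkene ends in two methyl groups.

Key step: step 8

Remark on the chemistry: the target is achiral, so its constitution alone satisfies the demand for a single enantiomer. The locants C1–C6 and O-2, O-4, O-6 below refer to the phloroglucinol ring as numbered above, and 3' refers to the second ring.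

Step 1
Reactants: 1 3-hydroxybenzoic acid
Product: 2 3-(tosyloxy)benzoic acid
Conditions: TsCl (1.1 equiv), NaOH (3 equiv), H2O–THF, 0 °C to rt; then aq HCl to pH 2
Reagents that add atoms: p-toluenesulfonyl chloride, Cc1ccc(S(=O)(=O)Cl)cc1
Why: Schotten–Baumann O-sulfonylation: in aqueous NaOH the phenoxide of 1 is sulfonylated, any mixed carboxylic–sulfonic anhydride is hydrolysed back to the carboxylate, and acidification should precipitate 2, whose aryl sulfonate later withstands Lewis acid, amine base, Pd(0) and heat and leaves only with hydroxide.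

Step 2
Reactants: 2 3-(tosyloxy)benzoic acid
Product: 3 3-(tosyloxy)benzoyl chloride
Conditions: SOCl2 (3 equiv), DMF (cat.), toluene, 70 °C; evaporate
Reagents that add atoms: thionyl chloride, O=S(Cl)Cl
Why: Standard conversion of a benzoic acid into its chloride with SOCl2 under Vilsmeier-type DMF catalysis, to which the aryl tosylate is inert.

Step 3
Reactants: 3 3-(tosyloxy)benzoyl chloride; 4 phloroglucinol (anhydrous, 1.3 equiv)
Product: 5 3-(2,4,6-trihydroxybenzoyl)phenyl 4-methylbenzenesulfonate (2,4,6-trihydroxy-3'-tosyloxybenzophenone)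
Conditions: AlCl3 (4 equiv), PhNO2, 0 to 60 °C; ice/aq HCl
Reagents that add atoms: none
Why: Friedel–Crafts C-acylation of phloroglucinol, in which any aryl ester formed first is carried on by AlCl3 through a Fries shift, the threefold symmetry of 4 allows only one monoketone, the chelated aroyl group deactivates the ring against a second acylation, and the sulfonate tolerates AlCl3 at this temperature.

Step 4
Reactants: 6 2-methylbut-3-yn-2-ol
Product: 8 methyl 2-methylbut-3-yn-2-yl carbonate, via lithium 2-methylbut-3-yn-2-olate 7 (not isolated)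
Conditions: n-BuLi (1.0 equiv), THF, −78 °C; ClCO2Me, −78 °C to rt
Reagents that add atoms: methyl chloroformate, COC(=O)Cl
Why: O-acylation of a preformed lithium alkoxide with a chloroformate, in which one equivalent of n-BuLi at −78 °C removes only the O–H proton and leaves the far less acidic alkyne C–H untouched.

Step 5
Reactants: 5 2,4,6-trihydroxy-3'-tosyloxybenzophenone; 8 methyl 2-methylbut-3-yn-2-yl carbonate (1.1 equiv)
Product: 9 3-[2,6-dihydroxy-4-(2-methylbut-3-yn-2-yloxy)benzoyl]phenyl 4-methylbenzenesulfonate (4-O-(1,1-dimethylpropargyl) ether of 5)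
Conditions: CuCl2·2H2O (2 mol %), DBU (1.05 equiv), MeCN, N2, −5 to 0 °C; cold aqueous work-up, bath below 25 °C
Reagents that add atoms: none
Why: Copper-catalysed propargylic etherification (copper acetylide, then copper allenylidene, captured at the tertiary carbon by the phenoxide) is the standard way to aryl 1,1-dimethylpropargyl ethers, and one equivalent of DBU should ionise only the 4-OH, the most acidic and least hindered hydroxyl because it lies para to the carbonyl and away from the aroyl group, while 0 °C keeps the new ether from rearranging.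

Step 6
Reactants: 10 2-methylbut-3-en-2-ol
Product: 12 tert-butyl 2-methylbut-3-en-2-yl carbonate, via lithium 2-methylbut-3-en-2-olate 11 (not isolated)
Conditions: n-BuLi (1.0 equiv), THF, 0 °C; Boc2O (1.1 equiv), 0 °C to rt; H2O quench
Reagents that add atoms: di-tert-butyl dicarbonate, CC(C)(C)OC(=O)OC(=O)OC(C)(C)C
Why: Acylation of the preformed tertiary lithium alkoxide with Boc2O (mixed carbonate formation) is the usual access to this reagent, the expelled tert-butyl carbonate anion simply collapsing to CO2 and tert-butoxide.

Step 7
Reactants: 9 4-O-(1,1-dimethylpropargyl) ether; 12 tert-butyl 2-methylbut-3-en-2-yl carbonate (1.3 equiv)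
Product: 13 3-[2-hydroxy-6-(2-methylbut-3-en-2-yloxy)-4-(2-methylbut-3-yn-2-yloxy)benzoyl]phenyl 4-methylbenzenesulfonate (bis-ether: 1,1-dimethylallyl on O-2, 1,1-dimethylpropargyl on O-4, free 6-OH)
Conditions: Pd(PPh3)4 (5 mol %), THF (degassed), 0 °C, 20–30 min; cold chromatography on Et3N-washed silica
Reagents that add atoms: none
Why: Tsuji–Trost-type decarboxylative O-allylation: Pd(0) ionises 12 to a 1,1-dimethyl-π-allyl complex, CO2 and tert-butoxide, the latter deprotonates the one ortho hydroxyl that the carbonyl oxygen is not chelating, and the phenoxide attacks the more substituted allyl terminus under kinetic control to give the branched ether, after which the last hydroxyl is held permanently in the hydrogen bond and does not react, the low temperature and short time prevent re-ionisation to the linear prenyl ether, and the aryl tosylate and alkyne are left alone by Pd(PPh3)4 at 0 °C.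

Step 8
Reactants: 13 bis-ether (allyl on O-2, propargyl on O-4)
Product: 19 3-[5,7-dihydroxy-2,2-dimethyl-8-(3-methylbut-2-enyl)-2H-chromene-6-carbonyl]phenyl 4-methylbenzenesulfonate (O-tosyl target), via C3-prenyl dienone 14 (not isolated), via 3-prenylphenol propargyl ether 15 (not isolated), via C5-allenyl dienone 16 (not isolated), via ortho-allenylphenol 17 (not isolated), via (Z)-vinyl ortho-quinone methide 18 (not isolated)
Conditions: o-xylene (degassed, 0.02 M), PhNEt2 (1 equiv, proton buffer), Ar, base-washed glassware, 105 °C until 13 is consumed, then 144 °C (reflux); chromatography on Et3N-washed silica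
Reagents that add atoms: none
Why: Proposed new method: near 105 °C the tertiary allyl ether on O-2 of 13 should undergo a chair-like aromatic Claisen [3,3] shift to C3, its only free ortho carbon because C1 carries the aroyl group, which forms the C3–CH2 bond in dienone 14 and, after tautomerisation, the 3-prenylphenol 15. At reflux the propargyl ether on O-4 should then shift [3,3] to C5, forming the C5–CH= bond in allenyl dienone 16, which enolises to ortho-allenylphenol 17 and passes by a 1,5-H shift from O4–H to the central allene carbon into the (Z)-vinyl ortho-quinone methide 18. The 2,2-dimethyl-2H-pyran, the only ring closed, forms by thermal disrotatory oxa-6π electrocyclisation of 18 through the O4–CMe2 bond, which restores the benzene ring in 19. The closest known reaction types are the Claisen rearrangement of aryl 1,1-dimethylallyl ethers to ortho-prenylphenols and the propargyl Claisen/1,5-H shift/electrocyclisation of aryl 1,1-dimethylpropargyl ethers to 2,2-dimethylchromenes, both established separately on hydroxyaryl ketones; what is new is running them on one ring in one heating operation. The step needs the two C5 units to end on different ring carbons and the pyran to close on O-4 rather than O-6: the first is secured by the lower barrier and single terminus of the allyl shift and by the lone O6–H···O=C chelate of 13, which favours the Kekulé form with C1=C6, C2=C3 and C4=C5 double bonds and so points O-2 to C3 and O-4 to C5 (either order of events then converges on 19), the second by the hydrogen bond to the ketone, which turns O6–H away from the allene, whereas O4–H, para to the carbonyl, is the most acidic and never chelated hydroxyl and is free to deliver its hydrogen. No stereocentre survives, since the sp3 carbons C3 of 14 and C5 of 16 are erased on tautomerisation, so there is nothing to control.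

Step 9
Reactants: 19 O-tosyl target
Product: 20 (5,7-dihydroxy-2,2-dimethyl-8-(3-methylbut-2-enyl)-2H-chromen-6-yl)(3-hydroxyphenyl)methanone (target CNP0424359.0)
Conditions: KOH (8 equiv), 1,4-dioxane–H2O (1:1), Ar, 70 °C; AcOH to pH 6–7, 0 °C
Reagents that add atoms: none
Why: Saponification of an aryl sulfonate by attack of hydroxide at sulfur, which releases the 3'-phenoxide while chromene, prenyl group and diaryl ketone are inert to base; an alcohol-free medium avoids an alkyl tosylate that could O-alkylate the phenoxides, argon guards the electron-rich phenoxides against autoxidation, and neutralisation with a weak acid avoids acid-catalysed cyclisation of the prenyl group onto the neighbouring 7-OH.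

**Compound list**
1 | 3-hydroxybenzoic acid | O=C(O)c1cccc(O)c1 | starting material
2 | 3-(tosyloxy)benzoic acid | Cc1ccc(S(=O)(=O)Oc2cccc(C(=O)O)c2)cc1 | intermediate
3 | 3-(tosyloxy)benzoyl chloride | Cc1ccc(S(=O)(=O)Oc2cccc(C(=O)Cl)c2)cc1 | intermediate
4 | phloroglucinol | Oc1cc(O)cc(O)c1 | starting material
5 | 3-(2,4,6-trihydroxybenzoyl)phenyl 4-methylbenzenesulfonate | Cc1ccc(S(=O)(=O)Oc2cccc(C(=O)c3c(O)cc(O)cc3O)c2)cc1 | intermediate
6 | 2-methylbut-3-yn-2-ol | C#CC(C)(C)O | starting material
7 | lithium 2-methylbut-3-yn-2-olate (not isolated) | [Li+].[O-]C(C)(C)C#C | intermediate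
8 | methyl 2-methylbut-3-yn-2-yl carbonate | COC(=O)OC(C)(C)C#C | intermediate
9 | 3-[2,6-dihydroxy-4-(2-methylbut-3-yn-2-yloxy)benzoyl]phenyl 4-methylbenzenesulfonate | Cc1ccc(S(=O)(=O)Oc2cccc(C(=O)c3c(O)cc(OC(C)(C)C#C)cc3O)c2)cc1 | intermediate
10 | 2-methylbut-3-en-2-ol | C=CC(C)(C)O | starting material
11 | lithium 2-methylbut-3-en-2-olate (not isolated) | [Li+].[O-]C(C)(C)C=C | intermediate
12 | tert-butyl 2-methylbut-3-en-2-yl carbonate | C=CC(C)(C)OC(=O)OC(C)(C)C | intermediate
13 | 3-[2-hydroxy-6-(2-methylbut-3-en-2-yloxy)-4-(2-methylbut-3-yn-2-yloxy)benzoyl]phenyl 4-methylbenzenesulfonate | Cc1ccc(S(=O)(=O)Oc2cccc(C(=O)c3c(O)cc(OC(C)(C)C#C)cc3OC(C)(C)C=C)c2)cc1 | intermediate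
14 | C3-prenyl dienone: cyclohexa-2,4-dienone with C2=O, sp3 C3 (H, prenyl; transient, racemic), 4-O-propargyl, 6-OH, 1-aroyl (not isolated) | CC(C)=CCC1C(=O)C(C(=O)c2cccc(OS(=O)(=O)c3ccc(C)cc3)c2)=C(O)C=C1OC(C)(C)C#C | intermediate
15 | 3-[2,6-dihydroxy-3-(3-methylbut-2-enyl)-4-(2-methylbut-3-yn-2-yloxy)benzoyl]phenyl 4-methylbenzenesulfonate (not isolated) | CC(C)=CCc1c(O)c(C(=O)c2cccc(OS(=O)(=O)c3ccc(C)cc3)c2)c(O)cc1OC(C)(C)C#C | intermediate
16 | C5-allenyl dienone: C4=O, sp3 C5 (H, 3-methylbuta-1,2-dienyl; transient, racemic), 3-prenyl, 2- and 6-OH, 1-aroyl (not isolated) | CC(C)=CCC1=C(O)C(C(=O)c2cccc(OS(=O)(=O)c3ccc(C)cc3)c2)=C(O)C(C=C=C(C)C)C1=O | intermediate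
17 | 3-[2,4,6-trihydroxy-3-(3-methylbuta-1,2-dienyl)-5-(3-methylbut-2-enyl)benzoyl]phenyl 4-methylbenzenesulfonate (not isolated) | CC(C)=CCc1c(O)c(C(=O)c2cccc(OS(=O)(=O)c3ccc(C)cc3)c2)c(O)c(C=C=C(C)C)c1O | intermediate
18 | (Z)-vinyl ortho-quinone methide: C4=O, exocyclic C5=CH–CH=CMe2 with the vinyl group cis to C4 (not isolated) | CC(C)=CCC1=C(O)C(C(=O)c2cccc(OS(=O)(=O)c3ccc(C)cc3)c2)=C(O)/C(=C/C=C(C)C)C1=O | intermediate
19 | 3-[5,7-dihydroxy-2,2-dimethyl-8-(3-methylbut-2-enyl)-2H-chromene-6-carbonyl]phenyl 4-methylbenzenesulfonate | CC(C)=CCc1c(O)c(C(=O)c2cccc(OS(=O)(=O)c3ccc(C)cc3)c2)c(O)c2c1OC(C)(C)C=C2 | intermediate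
20 | (5,7-dihydroxy-2,2-dimethyl-8-(3-methylbut-2-enyl)-2H-chromen-6-yl)(3-hydroxyphenyl)methanone | CC(C)=CCc1c(O)c(C(=O)c2cccc(O)c2)c(O)c2c1OC(C)(C)C=C2 | target

**Count**
Total steps: 9. Longest linear sequence: 7 (steps 1, 2, 3, 5, 7, 8, 9).

**Steps most likely to fail**

Step 8.
- The propargyl shift may begin before the allyl shift is finished and run to C3, which would leave the allyl ether without an open ortho site.
- The tertiary allyl ether may fragment with loss of isoprene.
- The hydrogen shift and ring closure may start from O-6 instead of O-4.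

Fallback with known chemistry, from 9 back to 19: the two C5 units are brought in by separate operations, and the prenyl group arrives as an electrophile. Ether 9, in which C3 and C5 are still equivalent, is heated alone in refluxing o-xylene. The established propargyl Claisen/1,5-H shift/oxa-6π sequence then has only one ring carbon type to use and should give 3-(5,7-dihydroxy-2,2-dimethyl-2H-chromene-6-carbonyl)phenyl 4-methylbenzenesulfonate F1. Its single remaining ring CH (chromene C8) is then C-prenylated with prenyl bromide and aqueous KOH at 0 °C, the classical alkylation of acylphloroglucinol anions, which leads to 19.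

Step 7.
- Ionisation by Pd(0) is reversible, so the branched ether may drift to the linear prenyl ether.
- The electron-rich ring may be allylated at carbon.
- The hindered ortho hydroxyl may react sluggishly.
- Pd(0) may attack the propargylic ether.

Fallback, from 5 back to 13: the allyl ether is made by the classical propargyl ether/semihydrogenation route before the O-4 propargyl group is present.
- The 4-OH of 5 is silylated selectively (TIPSCl, imidazole, DMF, 0 °C) to give 3-[2,6-dihydroxy-4-(triisopropylsilyloxy)benzoyl]phenyl 4-methylbenzenesulfonate F2.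
- Copper-catalysed etherification with 8 (CuCl2 cat., DBU, MeCN, 0 °C) at one of the two equivalent ortho hydroxyls gives the 2-O-(1,1-dimethylpropargyl) 4-O-TIPS ether F3.
- Lindlar semihydrogenation (H2, Pd/CaCO3–Pb, quinoline, EtOAc, rt) gives the 2-O-(1,1-dimethylallyl) 4-O-TIPS ether F4.
- Buffered fluoride (TBAF, AcOH, THF, 0 °C) removes the silyl group to give 3-[2,4-dihydroxy-6-(2-methylbut-3-en-2-yloxy)benzoyl]phenyl 4-methylbenzenesulfonate F5.
- A second copper-catalysed etherification with 8 at the liberated 4-OH, under the conditions of step 5, gives 13.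

Step 3.
- O-acylation may occur without a subsequent Fries shift.
- A second acylation may take place.
- Poor solubility of the aluminium phenoxide complexes may hold back conversion.

Fallback, from 3 back to 5: the ring is acylated in protected form. Acid chloride 3 is combined with purchased 1,3,5-trimethoxybenzene (AlCl3, CH2Cl2, 0 °C), a clean Friedel–Crafts acylation of a soluble arene, to give 3-(2,4,6-trimethoxybenzoyl)phenyl 4-methylbenzenesulfonate F6. Exhaustive ether cleavage with excess BBr3 (CH2Cl2, −78 °C to rt), to which the sulfonate is inert, gives 5.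

**Further compounds**
F1 | step 8 | 3-(5,7-dihydroxy-2,2-dimethyl-2H-chromene-6-carbonyl)phenyl 4-methylbenzenesulfonate | CC1(C)C=Cc2c(O1)cc(O)c(C(=O)c1cccc(OS(=O)(=O)c3ccc(C)cc3)c1)c2O
F2 | step 7 | 3-[2,6-dihydroxy-4-(triisopropylsilyloxy)benzoyl]phenyl 4-methylbenzenesulfonate | Cc1ccc(S(=O)(=O)Oc2cccc(C(=O)c3c(O)cc(O[Si](C(C)C)(C(C)C)C(C)C)cc3O)c2)cc1
F3 | step 7 | 3-[2-hydroxy-6-(2-methylbut-3-yn-2-yloxy)-4-(triisopropylsilyloxy)benzoyl]phenyl 4-methylbenzenesulfonate | Cc1ccc(S(=O)(=O)Oc2cccc(C(=O)c3c(O)cc(O[Si](C(C)C)(C(C)C)C(C)C)cc3OC(C)(C)C#C)c2)cc1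
F4 | step 7 | 3-[2-hydroxy-6-(2-methylbut-3-en-2-yloxy)-4-(triisopropylsilyloxy)benzoyl]phenyl 4-methylbenzenesulfonate | Cc1ccc(S(=O)(=O)Oc2cccc(C(=O)c3c(O)cc(O[Si](C(C)C)(C(C)C)C(C)C)cc3OC(C)(C)C=C)c2)cc1
F5 | step 7 | 3-[2,4-dihydroxy-6-(2-methylbut-3-en-2-yloxy)benzoyl]phenyl 4-methylbenzenesulfonate | Cc1ccc(S(=O)(=O)Oc2cccc(C(=O)c3c(O)cc(O)cc3OC(C)(C)C=C)c2)cc1
F6 | step 3 | 3-(2,4,6-trimethoxybenzoyl)phenyl 4-methylbenzenesulfonate | COc1cc(OC)c(C(=O)c2cccc(OS(=O)(=O)c3ccc(C)cc3)c2)c(OC)c1
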